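**Retrosynthetic overview**
1. Oxolane numbering used below: O1, C2 (aryl), C3 (CH2OH), C4 (aroyl), C5 (CH2). The enabling feature is the array O1–C5H2–C4H–C(=O)Ar, a β-alkoxy ketone in which C5 is the β-carbon and C4 the enolisable α-carbon of the exocyclic aryl ketone.
2. Key disconnection O1–C5: the carbonyl carbon, C4 and C5 are stored as a 1-arylcyclopropanol. Oxidative cleavage of its C(OH)–CH2 bond unveils the ketone and an α-methylene group, the free benzylic O1–H closes the oxolane at C5, and C4 settles by equilibration, so all cyclopropanol diastereomers converge.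
3. The benzylic C2–O1 bond is neither made nor broken in this closure, so the contra-thermodynamic 2,3-cis relationship set earlier is carried through unchanged.
4. The cyclopropanol comes from a Kulinkovich hydroxycyclopropanation of a syn homoallylic alcohol with methyl 3,4,5-trimethoxybenzoate. C2 and C3 come from one catalytic asymmetric syn-(borylmethyl)allylation of 3,4,5-trimethoxybenzaldehyde with the (Z)-1,4-diborylbut-2-ene made from butadiene.
5. Ring order: temporary cyclopropane (step 4), then the oxolane at the expense of the cyclopropane (step 5).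

Key step: step 5

Assumption: (S)-TRIP is taken to direct the allyl unit to the Si face of the aldehyde, by analogy with the Re-face preference of the (R)-acid in allyl- and crotylborations of benzaldehydes. If the sense proves opposite, the (R)-acid is used.

**Step 1**
Reactants: 1 buta-1,3-diene; 2 bis(pinacolato)diboron
Product: 3 (Z)-1,4-bis(4,4,5,5-tetramethyl-1,3,2-dioxaborolan-2-yl)but-2-ene
Conditions: Pt(PPh3)4 (3 mol %), toluene, 80 °C, sealed vessel
Reagents that add atoms: none
Why: Platinum-catalysed 1,4-diboration of a 1,3-diene, in which oxidative addition of the B–B bond to zerovalent platinum, insertion of the s-cis diene and reductive elimination from the allyl intermediate should give the (Z)-alkene whose geometry later encodes the C2/C3 relationship.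

**Step 2**
Reactants: 3 (Z)-1,4-bis(pinacolatoboryl)but-2-ene; 4 3,4,5-trimethoxybenzaldehyde
Product: 6 (1S,2S)-2-ethenyl-1-(3,4,5-trimethoxyphenyl)propane-1,3-diol, via bis-boronate adduct 5 (not isolated)
Conditions: (S)-TRIP [(S)-3,3'-bis(2,4,6-triisopropylphenyl)-1,1'-binaphthyl-2,2'-diyl hydrogen phosphate] (5 mol %), 4 Å MS, toluene, −30 °C; then THF, aq NaOH, H2O2, 0 °C
Reagents that add atoms: hydrogen peroxide, OO
Why: Chiral phosphoric acid-catalysed allylboration (a syn-(borylmethyl)allylation) through a closed chair Zimmerman–Traxler transition state, in which the (Z)-geometry places CH2Bpin axial and sets the syn C2/C3 relationship, the acid bound to the boronate shields one aldehyde face and sets the absolute configuration, and oxidation of the remaining primary C–B bond then gives the CH2OH group.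

**Step 3**
Reactants: 6 (1S,2S)-2-ethenyl-1-(3,4,5-trimethoxyphenyl)propane-1,3-diol
Product: 7 (1S,2S)-2-{[(tert-butyldimethylsilyl)oxy]methyl}-1-(3,4,5-trimethoxyphenyl)but-3-en-1-ol
Conditions: TBSCl (1.05 equiv), imidazole, CH2Cl2, 0 °C
Reagents that add atoms: tert-butyldimethylsilyl chloride, CC(C)(C)[Si](C)(C)Cl
Why: Sterically controlled selective silylation of the primary over the hindered secondary benzylic hydroxyl, which touches no stereocentre and leaves O1 as the only free oxygen nucleophile for step 5.

**Step 4**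
Reactants: 7 silyl-protected syn homoallylic alcohol; 8 methyl 3,4,5-trimethoxybenzoate
Product: 9 2-[(2S,3S)-1-[(tert-butyldimethylsilyl)oxy]-3-hydroxy-3-(3,4,5-trimethoxyphenyl)propan-2-yl]-1-(3,4,5-trimethoxyphenyl)cyclopropan-1-ol (mixture of diastereomers at the two cyclopropane carbons, used as such)
Conditions: Ti(OiPr)4 (1.2 equiv), c-C5H9MgCl (5 equiv, slow addition), 8 (1.5 equiv), THF, 0 °C to rt
Reagents that add atoms: none
Why: Kulinkovich hydroxycyclopropanation in its olefin-exchange variant, in which the titanacyclopropane made from Ti(OiPr)4 and the Grignard reagent exchanges cyclopentene for the terminal alkene of 7 (assisted by the homoallylic titanium alkoxide) and adds twice to the ester carbonyl, the two new stereocentres needing no control because step 5 erases both.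

**Step 5**
Reactants: 9 cyclopropanol mixture
Product: 12 [(3R,4S,5S)-4-{[(tert-butyldimethylsilyl)oxy]methyl}-5-(3,4,5-trimethoxyphenyl)oxolan-3-yl](3,4,5-trimethoxyphenyl)methanone, via alpha-methylene ketone 10 (not isolated), via C4-epimer 11 (not isolated)
Conditions: Cu(OAc)2 (20 mol %), 2,2'-bipyridine (20 mol %), O2 (1 atm), MeCN, 50 °C; then Ar purge, DBU (0.3 equiv), rt, same flask
Reagents that add atoms: none
Why: The divalent copper alkoxide of the cyclopropanol should undergo β-carbon elimination at the less substituted C(OH)–CH2 bond to a β-cuprio ketone that is oxidised, with O2 as terminal oxidant, to the α-methylene ketone 10, so both stereocentres of the three-membered ring are erased and every diastereomer of 9 converges on one intermediate. The free benzylic hydroxyl O1 then adds to the terminal CH2 (C5) of the enone in a 5-endo-trig oxa-Michael closure of the oxolane, and a direct C–O reductive elimination from a six-membered trivalent copper alkyl alkoxide would form the same bond. The closest known reaction type is the copper-catalysed oxidative ring-opening cyclisation of hydroxy-tethered cyclopropanols to 3-acyltetrahydrofurans, supported by 5-endo-trig alkoxide additions to 1,1-disubstituted vinyl sulfones. C4 is the only new stereocentre: enolate protonation should give 12 together with the all-cis epimer 11, and DBU equilibrates them through the enolate (and through reversible retro-oxa-Michael opening) to the isomer whose aroyl group is trans to the C3 side chain and on the face opposite to the cis C2-aryl/C3-CH2OTBS pair. The step needs selectivity between the two oxygens and between the two cyclopropane bonds: the primary oxygen is silylated so only O1 can close, the unhindered CH2 is the carbon preferred by a two-electron metalation, and attack of O1 on the carbonyl gives only a reversible lactol. C2 and C3 stay untouched because neither C–H is acidic and the benzylic C2–O1 bond is never broken.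

**Step 6**
Reactants: 12 silyl-protected oxolane
Product: 13 [(3R,4S,5S)-4-(hydroxymethyl)-5-(3,4,5-trimethoxyphenyl)oxolan-3-yl](3,4,5-trimethoxyphenyl)methanone (target)
Conditions: HF·pyridine, pyridine, THF, 0 °C to rt
Reagents that add atoms: none
Why: Fluoride-mediated desilylation under buffered, weakly acidic conditions, which avoids both base (retro-oxa-Michael opening followed by closure through the freed primary hydroxyl) and strong acid (ionisation of the benzylic C2–O1 bond), so all three stereocentres are retained.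

**Compound list**
1 | buta-1,3-diene | C=CC=C | starting material
2 | bis(pinacolato)diboron | CC1(C)OB(OC1(C)C)B2OC(C)(C)C(C)(C)O2 | starting material
3 | (Z)-1,4-bis(4,4,5,5-tetramethyl-1,3,2-dioxaborolan-2-yl)but-2-ene | CC1(C)OB(C/C=C\CB2OC(C)(C)C(C)(C)O2)OC1(C)C | intermediate
4 | 3,4,5-trimethoxybenzaldehyde | COc1cc(C=O)cc(OC)c1OC | starting material
5 | pinacol borate of (1S,2R)-2-[(pinacolatoboryl)methyl]-1-(3,4,5-trimethoxyphenyl)but-3-en-1-ol (not isolated) | CC1(C)OB(O[C@H](c2cc(OC)c(OC)c(OC)c2)[C@@H](C=C)CB3OC(C)(C)C(C)(C)O3)OC1(C)C | intermediate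
6 | (1S,2S)-2-ethenyl-1-(3,4,5-trimethoxyphenyl)propane-1,3-diol | O[C@H](c1cc(OC)c(OC)c(OC)c1)[C@@H](C=C)CO | intermediate
7 | (1S,2S)-2-{[(tert-butyldimethylsilyl)oxy]methyl}-1-(3,4,5-trimethoxyphenyl)but-3-en-1-ol | O[C@H](c1cc(OC)c(OC)c(OC)c1)[C@@H](C=C)CO[Si](C)(C)C(C)(C)C | intermediate
8 | methyl 3,4,5-trimethoxybenzoate | COC(=O)c1cc(OC)c(OC)c(OC)c1 | starting material
9 | 2-[(2S,3S)-1-[(tert-butyldimethylsilyl)oxy]-3-hydroxy-3-(3,4,5-trimethoxyphenyl)propan-2-yl]-1-(3,4,5-trimethoxyphenyl)cyclopropan-1-ol, mixture at the two cyclopropane carbons | O[C@H](c1cc(OC)c(OC)c(OC)c1)[C@@H](C2CC2(O)c3cc(OC)c(OC)c(OC)c3)CO[Si](C)(C)C(C)(C)C | intermediate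
10 | (3S,4S)-3-{[(tert-butyldimethylsilyl)oxy]methyl}-4-hydroxy-2-methylidene-1,4-bis(3,4,5-trimethoxyphenyl)butan-1-one (not isolated) | O[C@H](c1cc(OC)c(OC)c(OC)c1)[C@@H](C(=C)C(=O)c2cc(OC)c(OC)c(OC)c2)CO[Si](C)(C)C(C)(C)C | intermediate
11 | [(3S,4S,5S)-4-{[(tert-butyldimethylsilyl)oxy]methyl}-5-(3,4,5-trimethoxyphenyl)oxolan-3-yl](3,4,5-trimethoxyphenyl)methanone, all-cis C4-epimer (not isolated) | COc1cc(C(=O)[C@@H]2CO[C@H](c3cc(OC)c(OC)c(OC)c3)[C@@H]2CO[Si](C)(C)C(C)(C)C)cc(OC)c1OC | intermediate
12 | [(3R,4S,5S)-4-{[(tert-butyldimethylsilyl)oxy]methyl}-5-(3,4,5-trimethoxyphenyl)oxolan-3-yl](3,4,5-trimethoxyphenyl)methanone | COc1cc(C(=O)[C@H]2CO[C@H](c3cc(OC)c(OC)c(OC)c3)[C@@H]2CO[Si](C)(C)C(C)(C)C)cc(OC)c1OC | intermediate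
13 | [(3R,4S,5S)-4-(hydroxymethyl)-5-(3,4,5-trimethoxyphenyl)oxolan-3-yl](3,4,5-trimethoxyphenyl)methanone | COc1cc(C(=O)[C@H]2CO[C@H](c3cc(OC)c(OC)c(OC)c3)[C@@H]2CO)cc(OC)c1OC | target

**Total step count:** 6. **Longest linear sequence:** 6 steps (1 to 3 to 6 to 7 to 9 to 12 to 13).

**Steps most likely to fail**

Step 5. Three processes may intervene. A one-electron pathway may cleave the more substituted cyclopropane bond. The homoenolate may be protonated before it is oxidised. The benzylic alcohol or the enolisable product may be oxidised by air.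
- The fallback separates C–C cleavage from C–O closure and sets out from 9.
- The secondary benzylic hydroxyl is silylated selectively (TESCl, imidazole, CH2Cl2, −20 °C) to the O1-triethylsilyl cyclopropanol F1.
- Pd(OAc)2 (10 mol %), pyridine, O2, toluene, 80 °C then opens the ring by β-carbon elimination at the CH2–C(OH) bond on divalent palladium, followed by β-hydride elimination. This is a known conversion of 1,2-disubstituted cyclopropanols into α-methylene ketones, and it should give the O1-triethylsilyl enone F2.
- PPTS in MeOH at 0 °C removes the triethylsilyl group in the presence of the primary TBS ether and liberates 10, which DBU closes and equilibrates. The route is rejoined at 12.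

Step 4. Olefin exchange may be slow at the allylically branched alkene, and the Grignard reagent may add directly to the electron-rich ester.
- The fallback brings the carbons in by another order and sets out from 7.
- Hydroboration with 9-BBN and NaOH/H2O2 gives the 1,4-diol F3.
- TEMPO/PhI(OAc)2 oxidises the primary alcohol through the lactol to the cis-lactone F4.
- 3,4,5-Trimethoxyphenyllithium F5 (from 5-bromo-1,2,3-trimethoxybenzene and n-BuLi, THF, −78 °C) adds once to give the γ-hydroxy ketone F6, which is in equilibrium with its lactol.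
- Mannich-type α-methylenation with paraformaldehyde and diisopropylammonium trifluoroacetate in THF supplies C5 and gives 10, which DBU closes. The route is rejoined at 12.

Step 2. The (Z)-geometry of the reagent may erode, or facial selectivity may be poor with the electron-rich aldehyde.
- The fallback sets C3 by another catalytic reaction, corrects C2 afterwards, and sets out from 4.
- The first reaction is an iridium-catalysed transfer-hydrogenative (hydroxymethyl)allylation with 4,7-dihydro-1,3-dioxepin-2-one. Its conditions are [Ir(cod)Cl]2, SEGPHOS in the enantiomer that gives 2S, 4-cyano-3-nitrobenzoic acid, Cs2CO3, 2-propanol, THF, 90 °C. This reaction type is anti-selective and should give the anti diol F7.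
- TBSCl/imidazole gives the primary silyl ether F8.
- Mitsunobu inversion at the carbinol (4-nitrobenzoic acid, PPh3, DIAD, THF, 0 °C) gives the inverted 4-nitrobenzoate F9.
- K2CO3 in MeOH cleaves the ester, and the route is rejoined at 7.

**Further compounds**
F1 | step 5 | 2-[(2S,3S)-1-[(tert-butyldimethylsilyl)oxy]-3-[(triethylsilyl)oxy]-3-(3,4,5-trimethoxyphenyl)propan-2-yl]-1-(3,4,5-trimethoxyphenyl)cyclopropan-1-ol | CC[Si](CC)(CC)O[C@H](c1cc(OC)c(OC)c(OC)c1)[C@@H](C2CC2(O)c3cc(OC)c(OC)c(OC)c3)CO[Si](C)(C)C(C)(C)C
F2 | step 5 | (3S,4S)-3-{[(tert-butyldimethylsilyl)oxy]methyl}-2-methylidene-4-[(triethylsilyl)oxy]-1,4-bis(3,4,5-trimethoxyphenyl)butan-1-one | CC[Si](CC)(CC)O[C@H](c1cc(OC)c(OC)c(OC)c1)[C@@H](C(=C)C(=O)c2cc(OC)c(OC)c(OC)c2)CO[Si](C)(C)C(C)(C)C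
F3 | step 4 | (1S,2S)-2-{[(tert-butyldimethylsilyl)oxy]methyl}-1-(3,4,5-trimethoxyphenyl)butane-1,4-diol | O[C@H](c1cc(OC)c(OC)c(OC)c1)[C@@H](CCO)CO[Si](C)(C)C(C)(C)C
F4 | step 4 | (4S,5S)-4-{[(tert-butyldimethylsilyl)oxy]methyl}-5-(3,4,5-trimethoxyphenyl)oxolan-2-one | O1[C@H](c2cc(OC)c(OC)c(OC)c2)[C@H](CO[Si](C)(C)C(C)(C)C)CC1=O
F5 | step 4 | 3,4,5-trimethoxyphenyllithium | [Li]c1cc(OC)c(OC)c(OC)c1
F6 | step 4 | (3S,4S)-3-{[(tert-butyldimethylsilyl)oxy]methyl}-4-hydroxy-1,4-bis(3,4,5-trimethoxyphenyl)butan-1-one | O[C@H](c1cc(OC)c(OC)c(OC)c1)[C@@H](CC(=O)c2cc(OC)c(OC)c(OC)c2)CO[Si](C)(C)C(C)(C)C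
F7 | step 2 | (1R,2S)-2-ethenyl-1-(3,4,5-trimethoxyphenyl)propane-1,3-diol | O[C@@H](c1cc(OC)c(OC)c(OC)c1)[C@@H](C=C)CO
F8 | step 2 | (1R,2S)-2-{[(tert-butyldimethylsilyl)oxy]methyl}-1-(3,4,5-trimethoxyphenyl)but-3-en-1-ol | O[C@@H](c1cc(OC)c(OC)c(OC)c1)[C@@H](C=C)CO[Si](C)(C)C(C)(C)C
F9 | step 2 | (1S,2S)-2-{[(tert-butyldimethylsilyl)oxy]methyl}-1-(3,4,5-trimethoxyphenyl)but-3-en-1-yl 4-nitrobenzoate | O=C(O[C@H](c1cc(OC)c(OC)c(OC)c1)[C@@H](C=C)CO[Si](C)(C)C(C)(C)C)c2ccc(cc2)[N+](=O)[O-]
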